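**Retrosynthetic overview**
1. The last disconnection is the C3′–C4′ bond in the middle of the decyl chain. Both carbons are traced back to carboxyl groups, so the target splits into 4-(3,4-dimethoxy-5-methyl-2-oxo-2H-pyran-6-yl)butanoic acid and 8-(acetylsulfanyl)octanoic acid. Their N-hydroxyphthalimide esters are joined by a nickel-electrocatalytic doubly decarboxylative coupling that gives the natural product itself.
2. The enabling feature is the unbranched, heteroatom-free (CH2)10 tether between ring atom C6 of the 2H-pyran-2-one and the thioacetate sulfur. C3′ and C4′ are plain methylenes, three carbons from the ring and seven from S, so each can be a primary radical with no cyclisation or fragmentation channel and no stereocentre at stake. The ring and the thioester are sensitive to oxidation but inert at mild cathodic potential, hence the reductive variant and not the anodic one.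
3. Pyranone half: C6, C1′–C3′ and the sacrificial carboxyl carbon are the five carbons of glutaric acid. C2–C5 with their oxygens come from methyl 2-methoxy-3-oxopentanoate (methyl methoxyacetate plus propionyl chloride).
4. Ring order: the only ring, the 2H-pyran-2-one, is closed in step 3 by O1–C2 lactonisation of an acyclic diketo ester, before the key step. 4-O-Methylation, ester cleavage and activation follow.
5. Sulfur half: 8-bromooctanoic acid plus potassium thioacetate, then activation.

Key step: step 9

Remark on the chemistry: the target has no stereocentre and no stereogenic double bond. It is achiral, so no enantiocontrol is needed. The labile stereocentres of the acyclic precursors become sp2 ring atoms.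

**Step 1**
Reactants: 1 methyl methoxyacetate; 2 propionyl chloride
Product: 4 methyl 2-methoxy-3-oxopentanoate, via methyl methoxyacetate lithium enolate 3 (not isolated)
Conditions: 1 (2 equiv), LDA (2 equiv), THF, −78 °C; then 2 (1 equiv), −78 → −20 °C; aq NH4Cl
Reagents that add atoms: none
Why: Crossed Claisen-type C-acylation of a preformed lithium ester enolate by an acid chloride, in which the second equivalent of enolate absorbs the acidic C2–H of the product; the new C2 stereocentre is racemic, labile and later becomes sp2.

**Step 2**
Reactants: 5 5-tert-butoxy-5-oxopentanoic acid (mono-tert-butyl glutarate)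
Product: 6 tert-butyl 5-[methoxy(methyl)amino]-5-oxopentanoate
Conditions: MeNH(OMe)·HCl, EDC·HCl, Et3N, DMAP (cat.), CH2Cl2, 0 °C → rt
Reagents that add atoms: N,O-dimethylhydroxylamine hydrochloride, CNOC.Cl
Why: Carbodiimide-mediated amidation (Weinreb amide synthesis) should engage only the free carboxyl group, since the tert-butyl ester is inert to the amine.

**Step 3**
Reactants: 4 methyl 2-methoxy-3-oxopentanoate; 6 tert-butyl 5-[methoxy(methyl)amino]-5-oxopentanoate
Product: 9 tert-butyl 4-(4-hydroxy-3-methoxy-5-methyl-2-oxo-2H-pyran-6-yl)butanoate, via dilithio dianion of the keto ester 7 (not isolated), via acyclic diketo diester 8 (not isolated)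
Conditions: 4, LDA (2.1 equiv), THF, −78 → 0 °C; 6, −78 → −10 °C; aq NH4Cl; crude 8, DBU, PhMe, rt → 60 °C; dilute acid work-up
Reagents that add atoms: none
Why: γ-Acylation of a β-keto ester dianion at its more basic terminal carbon by a Weinreb amide (the chelated tetrahedral adduct blocks over-addition and proton quench by the product), followed by DBU-promoted enol lactonisation (6-exo-trig attack of the C5 enolate oxygen on the methyl ester with loss of methanol), is the standard entry to 4-hydroxy-2-pyranones, and the bulky tert-butyl ester should stay out of Claisen- and Dieckmann-type side reactions.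

**Step 4**
Reactants: 9 tert-butyl 4-(4-hydroxy-3-methoxy-5-methyl-2-oxo-2H-pyran-6-yl)butanoate
Product: 10 tert-butyl 4-(3,4-dimethoxy-5-methyl-2-oxo-2H-pyran-6-yl)butanoate
Conditions: Me2SO4, K2CO3, acetone, reflux
Reagents that add atoms: dimethyl sulfate, COS(=O)(=O)OC
Why: O-Alkylation of the potassium salt of a 4-hydroxy-2-pyranone (a vinylogous acid) with a dialkyl sulfate, where the free ambident anion should react at the more charge-rich O4 to give the 4-methoxy-2-pyranone and not the 2-methoxy-4-pyranone.

**Step 5**
Reactants: 10 tert-butyl 4-(3,4-dimethoxy-5-methyl-2-oxo-2H-pyran-6-yl)butanoate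
Product: 11 4-(3,4-dimethoxy-5-methyl-2-oxo-2H-pyran-6-yl)butanoic acid
Conditions: TFA/CH2Cl2, 0 °C → rt
Reagents that add atoms: none
Why: Acidolysis of a tert-butyl ester through the tert-butyl cation (loss of isobutene) avoids hydroxide entirely, so the base-sensitive lactone and the C4 vinylogous ester should remain intact.

**Step 6**
Reactants: 11 4-(3,4-dimethoxy-5-methyl-2-oxo-2H-pyran-6-yl)butanoic acid
Product: 12 1,3-dioxoisoindolin-2-yl 4-(3,4-dimethoxy-5-methyl-2-oxo-2H-pyran-6-yl)butanoate
Conditions: N-hydroxyphthalimide, DIC, DMAP (cat.), CH2Cl2, rt
Reagents that add atoms: N-hydroxyphthalimide, O=C1c2ccccc2C(=O)N1O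
Why: Steglich-type carbodiimide esterification is the routine way to turn a primary alkanoic acid into its redox-active N-(acyloxy)phthalimide, and it does not touch the pyranone.

**Step 7**
Reactants: 13 8-bromooctanoic acid; 14 potassium thioacetate
Product: 15 8-(acetylsulfanyl)octanoic acid
Conditions: DMF, rt
Reagents that add atoms: none
Why: SN2 displacement of a primary bromide by the soft thioacetate anion, which is too weakly basic to be consumed by the free carboxylic acid.

**Step 8**
Reactants: 15 8-(acetylsulfanyl)octanoic acid
Product: 16 1,3-dioxoisoindolin-2-yl 8-(acetylsulfanyl)octanoate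
Conditions: N-hydroxyphthalimide, DIC, DMAP (cat.), CH2Cl2, rt
Reagents that add atoms: N-hydroxyphthalimide, O=C1c2ccccc2C(=O)N1O
Why: The same Steglich-type esterification as in step 6, in which the carbodiimide-activated carboxyl group is far more electrophilic than the S-alkyl thioacetate.

**Step 9**
Reactants: 12 1,3-dioxoisoindolin-2-yl 4-(3,4-dimethoxy-5-methyl-2-oxo-2H-pyran-6-yl)butanoate; 16 1,3-dioxoisoindolin-2-yl 8-(acetylsulfanyl)octanoate
Product: 17 lehualide H, S-[10-(3,4-dimethoxy-5-methyl-2-oxo-2H-pyran-6-yl)decyl] ethanethioate
Conditions: 12 (1 equiv), 16 (3 equiv), NiCl2·glyme (20 mol %), 4,4′,4″-tri-tert-butyl-2,2′:6′,2″-terpyridine (20 mol %), NaI, DMF, undivided cell, Zn(+)/Ni foam(−), constant current, rt, Ar; aq NH4Cl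
Reagents that add atoms: none
Why: Low-valent (terpyridine)nickel made at the cathode passes one electron to each N-(acyloxy)phthalimide, whose radical anion breaks at the N–O bond and loses CO2, so that 12 should give the primary 3-(pyranon-6-yl)propyl radical and 16 the primary 7-(acetylsulfanyl)heptyl radical; successive capture of both at nickel gives a dialkylnickel(III) species, and its reductive elimination forms the C3′–C4′ bond while the zinc anode delivers the two electrons. The closest known reaction type is the nickel-electrocatalytic doubly decarboxylative C(sp3)–C(sp3) coupling of two redox-active esters, the reductive counterpart of a mixed Kolbe electrolysis, which is established for primary–primary pairs. No ring is closed and no stereocentre is created, and both activating groups leave tracelessly in the same operation, so the product is the target itself. Chemoselectivity among the carbonyl-type groups is secured by the weak N–O bond and the low-lying phthalimide π* orbital of the redox-active esters, which accept an electron far more easily than the electron-rich 3,4-dimethoxypyranone or the unactivated S-alkyl thioacetate, whereas an anodic Kolbe variant would endanger exactly these two oxidisable groups. Cross- versus homo-coupling is only statistical, so the cheap ester 16 is used in excess and the polar pyranone serves as the chromatographic handle that separates 17 from homocoupled material. Neither radical has a fast intramolecular escape, since attack of the propyl radical on C6 or C5 of the ring would be a 4-exo or 5-endo closure and attack of the heptyl radical on sulfur would need an eight-membered transition state.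

**Compound list**
1 | methyl methoxyacetate | COCC(=O)OC | starting material
2 | propionyl chloride | CCC(=O)Cl | starting material
3 | lithium enolate of methyl methoxyacetate (not isolated) | COC=C([O-])OC.[Li+] | intermediate
4 | methyl 2-methoxy-3-oxopentanoate (racemic, C2 configurationally labile) | CCC(=O)C(OC)C(=O)OC | intermediate
5 | 5-tert-butoxy-5-oxopentanoic acid (mono-tert-butyl glutarate) | CC(C)(C)OC(=O)CCCC(=O)O | starting material
6 | tert-butyl 5-[methoxy(methyl)amino]-5-oxopentanoate | CON(C)C(=O)CCCC(=O)OC(C)(C)C | intermediate
7 | dilithio dianion (bis-enolate) of 4 (not isolated) | CC=C([O-])C(OC)=C([O-])OC.[Li+].[Li+] | intermediate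
8 | 9-tert-butyl 1-methyl 2-methoxy-4-methyl-3,5-dioxononanedioate (mixture of labile diastereomers and enol forms, carried on crude) | COC(=O)C(OC)C(=O)C(C)C(=O)CCCC(=O)OC(C)(C)C | intermediate
9 | tert-butyl 4-(4-hydroxy-3-methoxy-5-methyl-2-oxo-2H-pyran-6-yl)butanoate | COc1c(O)c(C)c(CCCC(=O)OC(C)(C)C)oc1=O | intermediate
10 | tert-butyl 4-(3,4-dimethoxy-5-methyl-2-oxo-2H-pyran-6-yl)butanoate | COc1c(C)c(CCCC(=O)OC(C)(C)C)oc(=O)c1OC | intermediate
11 | 4-(3,4-dimethoxy-5-methyl-2-oxo-2H-pyran-6-yl)butanoic acid | COc1c(C)c(CCCC(=O)O)oc(=O)c1OC | intermediate
12 | 1,3-dioxoisoindolin-2-yl 4-(3,4-dimethoxy-5-methyl-2-oxo-2H-pyran-6-yl)butanoate | COc1c(C)c(CCCC(=O)ON2C(=O)c3ccccc3C2=O)oc(=O)c1OC | intermediate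
13 | 8-bromooctanoic acid | OC(=O)CCCCCCCBr | starting material
14 | potassium thioacetate | CC(=O)[S-].[K+] | starting material
15 | 8-(acetylsulfanyl)octanoic acid | CC(=O)SCCCCCCCC(=O)O | intermediate
16 | 1,3-dioxoisoindolin-2-yl 8-(acetylsulfanyl)octanoate | CC(=O)SCCCCCCCC(=O)ON1C(=O)c2ccccc2C1=O | intermediate
17 | lehualide H, S-[10-(3,4-dimethoxy-5-methyl-2-oxo-2H-pyran-6-yl)decyl] ethanethioate (achiral) | COc1c(C)c(CCCCCCCCCCSC(C)=O)oc(=O)c1OC | target

**Total step count:** 9
**Longest linear sequence:** 6 (steps 1, 3, 4, 5, 6, 9)

**Steps most likely to fail**

1. Step 9. Statistical homocoupling and premature hydrogen abstraction by the primary radicals may erode the cross-coupling. Slow release of thiolate or acyl C–S insertion may deactivate the nickel catalyst.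
   - The fallback sets out from 12 and comes back at 17.
   - 7-Bromohept-1-ene is converted with magnesium into hept-6-enylmagnesium bromide F1. This is transmetalated with ZnCl2 (0.5 equiv) to bis(hept-6-enyl)zinc F2.
   - Nickel-catalysed decarboxylative alkyl–alkyl coupling of the Negishi type between F2 and 12 (NiCl2·glyme, 4,4′-di-tert-butyl-2,2′-bipyridine, THF/DMF, rt) forms the same C3′–C4′ bond with only one radical partner, so the statistical problem disappears. It should give 6-(dec-9-en-1-yl)-3,4-dimethoxy-5-methyl-2H-pyran-2-one F3.
   - Sulfur enters only after all metal catalysis, by anti-Markovnikov radical thiol–ene addition of thioacetic acid to the terminal alkene (AIBN, PhMe, 70 °C), which gives 17.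

2. Step 3. Proton transfer from the α-CH2 of the Weinreb amide to the strongly basic γ-carbanion may compete with acylation, so that both partners are merely returned.
   - The fallback sets out from 6 (together with dianion 7 made from 4) and comes back at 8. The C–C bond is formed at the aldehyde oxidation level.
   - DIBAL-H (1 equiv, CH2Cl2, −78 °C) reduces 6 to tert-butyl 5-oxopentanoate F4.
   - Aldol addition of 7 to F4 at −78 °C, which is much faster than enolisation, should give 9-tert-butyl 1-methyl 5-hydroxy-2-methoxy-4-methyl-3-oxononanedioate F5 as a mixture of diastereomers whose stereocentres are all erased later.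
   - Dess–Martin oxidation of F5 gives 8, which is closed with DBU as in the route.

3. Step 4. Alkylation of the ambident pyranone anion at the C2 carbonyl oxygen may divert material into the 2-methoxy-4-pyranone series.
   - The fallback sets out from 9 and comes back at 10. It reverses the polarity, so that C4 becomes the electrophile.
   - Sulfonylation of 9 (TsCl, Et3N, CH2Cl2, 0 °C) should give tert-butyl 4-[3-methoxy-5-methyl-2-oxo-4-(tosyloxy)-2H-pyran-6-yl]butanoate F6.
   - Addition–elimination of sodium methoxide at C4 (MeOH, 0 °C) then places the methoxy group at that carbon only and gives 10.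

**Further compounds**
F1 | step 9 | hept-6-enylmagnesium bromide | C=CCCCCC[Mg]Br
F2 | step 9 | bis(hept-6-enyl)zinc | C=CCCCCC[Zn]CCCCCC=C
F3 | step 9 | 6-(dec-9-en-1-yl)-3,4-dimethoxy-5-methyl-2H-pyran-2-one | COc1c(C)c(CCCCCCCCC=C)oc(=O)c1OC
F4 | step 3 | tert-butyl 5-oxopentanoate | O=CCCCC(=O)OC(C)(C)C
F5 | step 3 | 9-tert-butyl 1-methyl 5-hydroxy-2-methoxy-4-methyl-3-oxononanedioate (diastereomer mixture) | COC(=O)C(OC)C(=O)C(C)C(O)CCCC(=O)OC(C)(C)C
F6 | step 4 | tert-butyl 4-[3-methoxy-5-methyl-2-oxo-4-(tosyloxy)-2H-pyran-6-yl]butanoate | COc1c(OS(=O)(=O)c2ccc(C)cc2)c(C)c(CCCC(=O)OC(C)(C)C)oc1=O
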